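**Assumption:** the target has no stereocentres and its aryl–O axes rotate freely, so it is achiral; "single enantiomer" is taken to mean the given constitution, and no stereocontrol is needed. Formula C30H22O17; rings are labelled A–E from the 2,4,6-trihydroxyphenoxy end to the 3,4,5-trihydroxyphenoxy end.

## Retrosynthetic overview

1. Target ⇐ global hydrogenolysis of a fully protected pentamer (11 benzyl ethers plus one diphenylmethylene ketal on ring C).
2. Central B–O–C ether ⇐ proposed Ni-catalysed decarbonylative etherification of a "depside" aryl ester made from an A–B phenol and a C–D–E carboxylic acid; ring C is gallate, and its carboxyl carbon leaves as CO.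
3. A–B phenol ⇐ SNAr of 2,4,6-tris(benzyloxy)phenol (ring A) on a 2-fluoro-4,6-bis(benzyloxy)benzaldehyde (ring B), then Dakin oxidation (CHO → OH).
4. C–D–E acid ⇐ methyl gallate diphenylmethylene ketal; Ullmann coupling with 5-bromo-1,2,3-tris(benzyloxy)benzene (ring D); Vilsmeier/Dakin to hydroxylate ring D next to the ether; second Ullmann with the same bromide (ring E).
5. No ring is constructed; all five benzene rings are purchased. Order of joining: A+B; C+D, then E; finally (AB)+(CDE).

## Route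

### Fragment A–B

**Step 1**
Reactants: 1, 2,4,6-trihydroxybenzaldehyde; 2, benzyl bromide
Product: 3, 2,4,6-tris(benzyloxy)benzaldehyde
Conditions: BnBr (3.5 equiv), K2CO3, DMF, rt → 60 °C
Reagents that add atoms: benzyl bromide (2), BrCc1ccccc1
Why: Williamson O-benzylation of all three phenols; the formyl group lowers ring nucleophilicity so C-benzylation stays minor.

**Step 2**
Reactants: 3, 2,4,6-tris(benzyloxy)benzaldehyde
Product: 4, 2,4,6-tris(benzyloxy)phenol
Conditions: mCPBA, CH2Cl2, 0 °C → rt; then K2CO3, MeOH, rt (Ar)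
Reagents that add atoms: mCPBA, OOC(=O)c1cccc(Cl)c1 (one O)
Why: Baeyer–Villiger/Dakin oxidation, in which the very electron-rich 2,4,6-trialkoxyaryl group migrates and the aryl formate is methanolysed to the phenol.

**Step 3**
Reactants: 5, 1,3,5-trifluorobenzene; 6, benzyl alcohol
Product: 7, 1,3-bis(benzyloxy)-5-fluorobenzene
Conditions: BnOH (2.2 equiv), NaH, NMP, 0 → 100 °C
Reagents that add atoms: benzyl alcohol (6), OCc1ccccc1
Why: Double SNAr on the inductively activated trifluoroarene; the third substitution is much slower, so stoichiometry stops the reaction at the bis-ether.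

**Step 4**
Reactants: 7, 1,3-bis(benzyloxy)-5-fluorobenzene
Product: 8, 2,4-bis(benzyloxy)-6-fluorobenzaldehyde
Conditions: POCl3, DMF, 0 → 60 °C; aq NaOAc
Reagents that add atoms: DMF, CN(C)C=O (formyl carbon); water, O (carbonyl oxygen on iminium hydrolysis)
Why: Vilsmeier–Haack formylation goes ortho/para to the two OBn groups at the less hindered site next to F rather than between the two OBn groups (as with other 5-substituted resorcinol diethers); the minor 4-fluoro-2,6-isomer is removed by chromatography.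

**Step 5**
Reactants: 4, 2,4,6-tris(benzyloxy)phenol; 8, 2,4-bis(benzyloxy)-6-fluorobenzaldehyde
Product: 9, 2,4-bis(benzyloxy)-6-[2,4,6-tris(benzyloxy)phenoxy]benzaldehyde
Conditions: Cs2CO3, degassed DMSO, 90 °C, Ar
Reagents that add atoms: none (only reactants 4 and 8)
Why: SNAr of the aryloxide on the fluoride ortho to CHO; the Meisenheimer charge sits on the formyl-bearing carbon and on carbons that carry no OBn, so the meta-OBn groups do not deactivate.

**Step 6**
Reactants: 9, 2,4-bis(benzyloxy)-6-[2,4,6-tris(benzyloxy)phenoxy]benzaldehyde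
Product: 10, 2,4-bis(benzyloxy)-6-[2,4,6-tris(benzyloxy)phenoxy]phenol (A–B phenol)
Conditions: mCPBA (1.2 equiv), NaHCO3, CH2Cl2, 0 °C → rt; then K2CO3, MeOH, rt
Reagents that add atoms: mCPBA, OOC(=O)c1cccc(Cl)c1 (one O)
Why: Dakin/Baeyer–Villiger oxidation of an aldehyde flanked by two O-substituents and para to a third, which is far faster than any ring oxidation at 0 °C.

### Fragment C–D–E

**Step 7**
Reactants: 11, 5-bromo-1,2,3-trimethoxybenzene
Product: 12, 5-bromobenzene-1,2,3-triol
Conditions: BBr3 (4 equiv), CH2Cl2, −78 °C → rt; MeOH/H2O quench (Ar)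
Reagents that add atoms: none
Why: Standard BBr3 cleavage of aryl methyl ethers; the aryl bromide is inert.

**Step 8**
Reactants: 12, 5-bromobenzene-1,2,3-triol; 2, benzyl bromide
Product: 13, 5-bromo-1,2,3-tris(benzyloxy)benzene
Conditions: BnBr (3.5 equiv), K2CO3, DMF, 60 °C, Ar
Reagents that add atoms: benzyl bromide (2), BrCc1ccccc1
Why: Williamson O-benzylation; this one aryl bromide later supplies both ring D and ring E.

**Step 9**
Reactants: 14, methyl gallate; 15, dichlorodiphenylmethane
Product: 16, methyl 7-hydroxy-2,2-diphenyl-1,3-benzodioxole-5-carboxylate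
Conditions: Ph2CCl2 (1.5 equiv), neat, 180 °C, 15 min (−HCl)
Reagents that add atoms: dichlorodiphenylmethane (15), ClC(Cl)(c1ccccc1)c1ccccc1
Why: Ketalisation of a vicinal diol; only adjacent OH groups can close the dioxole, and the two possible ketals are identical by symmetry, so exactly one phenol stays free.

**Step 10**
Reactants: 16, methyl 7-hydroxy-2,2-diphenyl-1,3-benzodioxole-5-carboxylate; 13, 5-bromo-1,2,3-tris(benzyloxy)benzene
Product: 17, methyl 2,2-diphenyl-7-[3,4,5-tris(benzyloxy)phenoxy]-1,3-benzodioxole-5-carboxylate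
Conditions: CuI (10 mol%), picolinic acid (20 mol%), K3PO4, DMSO, 90 °C, Ar
Reagents that add atoms: none (only reactants 16 and 13)
Why: Ligand-accelerated Ullmann C–O coupling of an unhindered aryl bromide with a mono-ortho-substituted phenol; the ester and ketal tolerate K3PO4.

**Step 11**
Reactants: 17, methyl 2,2-diphenyl-7-[3,4,5-tris(benzyloxy)phenoxy]-1,3-benzodioxole-5-carboxylate
Product: 18, methyl 7-[3,4,5-tris(benzyloxy)-2-formylphenoxy]-2,2-diphenyl-1,3-benzodioxole-5-carboxylate
Conditions: POCl3, DMF, 0 → 70 °C; aq NaOAc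
Reagents that add atoms: DMF, CN(C)C=O (formyl carbon); water, O (carbonyl oxygen)
Why: Vilsmeier–Haack formylation; only tetra-oxygenated ring D is nucleophilic enough (ring C is deactivated by the ester), and its two free positions are equivalent, so a single regioisomer forms and mono-formylation switches the ring off.

**Step 12**
Reactants: 18, methyl 7-[3,4,5-tris(benzyloxy)-2-formylphenoxy]-2,2-diphenyl-1,3-benzodioxole-5-carboxylate
Product: 19, methyl 7-[3,4,5-tris(benzyloxy)-2-hydroxyphenoxy]-2,2-diphenyl-1,3-benzodioxole-5-carboxylate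
Conditions: mCPBA, NaHCO3, CH2Cl2, 0 °C → rt; then K2CO3, MeOH, rt
Reagents that add atoms: mCPBA, OOC(=O)c1cccc(Cl)c1 (one O)
Why: Dakin/Baeyer–Villiger oxidation of the electron-rich aldehyde; methanolysis cleaves only the formate, since the methyl ester is degenerate under K2CO3/MeOH.

**Step 13**
Reactants: 19, methyl 7-[3,4,5-tris(benzyloxy)-2-hydroxyphenoxy]-2,2-diphenyl-1,3-benzodioxole-5-carboxylate; 13, 5-bromo-1,2,3-tris(benzyloxy)benzene
Product: 20, methyl 2,2-diphenyl-7-{3,4,5-tris(benzyloxy)-2-[3,4,5-tris(benzyloxy)phenoxy]phenoxy}-1,3-benzodioxole-5-carboxylate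
Conditions: 13 (2 equiv), CuI (20 mol%), picolinic acid (40 mol%), K3PO4, DMSO, 105 °C, Ar
Reagents that add atoms: none (only reactants 19 and 13)
Why: Ullmann coupling of a 2,6-dioxygenated phenol with an unhindered aryl bromide, the classic fuhalol disconnection, using the Cu/picolinate system suited to di-ortho-substituted phenols.

**Step 14**
Reactants: 20, methyl ester above
Product: 21, 2,2-diphenyl-7-{3,4,5-tris(benzyloxy)-2-[3,4,5-tris(benzyloxy)phenoxy]phenoxy}-1,3-benzodioxole-5-carboxylic acid (C–D–E acid)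
Conditions: LiOH, THF/MeOH/H2O, 50 °C; citric acid work-up at 0 °C
Reagents that add atoms: lithium hydroxide/water, [Li+].[OH-] (acid OH oxygen)
Why: Ordinary saponification; benzyl ethers, diaryl ethers and the ketal are base-stable.

### Union and deprotection

**Step 15**
Reactants: 21, C–D–E acid; 10, A–B phenol
Product: 22, 2,4-bis(benzyloxy)-6-[2,4,6-tris(benzyloxy)phenoxy]phenyl 2,2-diphenyl-7-{3,4,5-tris(benzyloxy)-2-[3,4,5-tris(benzyloxy)phenoxy]phenoxy}-1,3-benzodioxole-5-carboxylate
Conditions: (COCl)2, cat. DMF, CH2Cl2, 0 °C → rt; then 10, Et3N, DMAP, CH2Cl2, rt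
Reagents that add atoms: none (only reactants 21 and 10)
Why: DMAP-catalysed acylation of a hindered phenol by an aroyl chloride; ester formation is far less sensitive to steric hindrance than direct O-arylation.

**Step 16** (proposed new step)
Reactants: 22, depside ester
Product: 23, 6-{2,4-bis(benzyloxy)-6-[2,4,6-tris(benzyloxy)phenoxy]phenoxy}-2,2-diphenyl-4-{3,4,5-tris(benzyloxy)-2-[3,4,5-tris(benzyloxy)phenoxy]phenoxy}-1,3-benzodioxole (protected pentamer)
Conditions: Ni(cod)2 (20 mol%), dcypt [3,4-bis(dicyclohexylphosphino)thiophene] (40 mol%), K3PO4, m-xylene, 150 °C, slow Ar sweep (−CO)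
Reagents that add atoms: none (CO is lost)
Why: Proposed new method: decarbonylative C(aryl)–O coupling of a polyoxygenated depside ester. Ni(0)/dcypt adds oxidatively to the C(acyl)–OAr bond (established for aryl arenecarboxylates; the di-ortho-substituted aryloxide disfavours competing C(aryl)–O insertion), the aroyl–Ni loses CO by 1,1-de-insertion, and (dcypt)Ni(Ar)(OAr′) reductively eliminates the diaryl ether. Reductive elimination should be helped by steric pressure from the 2,6-dioxygenated aryloxide and by the 3,4,5-trioxygenated aryl being roughly σ-neutral at its ipso carbon (two meta-O acceptors offset one para-O donor). The closest known reaction type is Ni- or Pd/dcypt decarbonylative etherification of aryl azinecarboxylates, which to my knowledge has not been shown for non-heteroaromatic polyalkoxybenzoates or di-ortho-substituted aryloxides.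

**Step 17**
Reactants: 23, protected pentamer
Product: 24, pseudopentafuhalol D
Conditions: H2 (1–3 bar), 20% Pd(OH)2/C, degassed THF/MeOH (1:1), rt; filter and concentrate under Ar, Sephadex LH-20
Reagents that add atoms: none
Why: Hydrogenolysis cleaves all eleven benzyl ethers (as toluene) and the doubly benzylic diphenylmethylene ketal (as diphenylmethane) while diaryl ethers are untouched; there is no stereocentre to set or lose.

## Compound list

1 | 2,4,6-trihydroxybenzaldehyde | O=Cc1c(O)cc(O)cc1O | starting material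
2 | benzyl bromide | BrCc1ccccc1 | starting material
3 | 2,4,6-tris(benzyloxy)benzaldehyde | O=Cc1c(OCc2ccccc2)cc(OCc2ccccc2)cc1OCc1ccccc1 | intermediate
4 | 2,4,6-tris(benzyloxy)phenol | Oc1c(OCc2ccccc2)cc(OCc2ccccc2)cc1OCc1ccccc1 | intermediate
5 | 1,3,5-trifluorobenzene | Fc1cc(F)cc(F)c1 | starting material
6 | benzyl alcohol | OCc1ccccc1 | starting material
7 | 1,3-bis(benzyloxy)-5-fluorobenzene | Fc1cc(OCc2ccccc2)cc(OCc2ccccc2)c1 | intermediate
8 | 2,4-bis(benzyloxy)-6-fluorobenzaldehyde | O=Cc1c(F)cc(OCc2ccccc2)cc1OCc1ccccc1 | intermediate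
9 | 2,4-bis(benzyloxy)-6-[2,4,6-tris(benzyloxy)phenoxy]benzaldehyde | O=Cc1c(Oc2c(OCc3ccccc3)cc(OCc3ccccc3)cc2OCc2ccccc2)cc(OCc2ccccc2)cc1OCc1ccccc1 | intermediate
10 | 2,4-bis(benzyloxy)-6-[2,4,6-tris(benzyloxy)phenoxy]phenol | Oc1c(Oc2c(OCc3ccccc3)cc(OCc3ccccc3)cc2OCc2ccccc2)cc(OCc2ccccc2)cc1OCc1ccccc1 | intermediate
11 | 5-bromo-1,2,3-trimethoxybenzene | COc1cc(Br)cc(OC)c1OC | starting material
12 | 5-bromobenzene-1,2,3-triol | Oc1cc(Br)cc(O)c1O | intermediate
13 | 5-bromo-1,2,3-tris(benzyloxy)benzene | Brc1cc(OCc2ccccc2)c(OCc2ccccc2)c(OCc2ccccc2)c1 | intermediate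
14 | methyl gallate | COC(=O)c1cc(O)c(O)c(O)c1 | starting material
15 | dichlorodiphenylmethane | ClC(Cl)(c1ccccc1)c1ccccc1 | starting material
16 | methyl 7-hydroxy-2,2-diphenyl-1,3-benzodioxole-5-carboxylate | COC(=O)c1cc(O)c2OC(c3ccccc3)(c3ccccc3)Oc2c1 | intermediate
17 | methyl 2,2-diphenyl-7-[3,4,5-tris(benzyloxy)phenoxy]-1,3-benzodioxole-5-carboxylate | COC(=O)c1cc(Oc2cc(OCc3ccccc3)c(OCc3ccccc3)c(OCc3ccccc3)c2)c2OC(c3ccccc3)(c3ccccc3)Oc2c1 | intermediate
18 | methyl 7-[3,4,5-tris(benzyloxy)-2-formylphenoxy]-2,2-diphenyl-1,3-benzodioxole-5-carboxylate | COC(=O)c1cc(Oc2cc(OCc3ccccc3)c(OCc3ccccc3)c(OCc3ccccc3)c2C=O)c2OC(c3ccccc3)(c3ccccc3)Oc2c1 | intermediate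
19 | methyl 7-[3,4,5-tris(benzyloxy)-2-hydroxyphenoxy]-2,2-diphenyl-1,3-benzodioxole-5-carboxylate | COC(=O)c1cc(Oc2cc(OCc3ccccc3)c(OCc3ccccc3)c(OCc3ccccc3)c2O)c2OC(c3ccccc3)(c3ccccc3)Oc2c1 | intermediate
20 | methyl 2,2-diphenyl-7-{3,4,5-tris(benzyloxy)-2-[3,4,5-tris(benzyloxy)phenoxy]phenoxy}-1,3-benzodioxole-5-carboxylate | COC(=O)c1cc(Oc2cc(OCc3ccccc3)c(OCc3ccccc3)c(OCc3ccccc3)c2Oc2cc(OCc3ccccc3)c(OCc3ccccc3)c(OCc3ccccc3)c2)c2OC(c3ccccc3)(c3ccccc3)Oc2c1 | intermediate
21 | 2,2-diphenyl-7-{3,4,5-tris(benzyloxy)-2-[3,4,5-tris(benzyloxy)phenoxy]phenoxy}-1,3-benzodioxole-5-carboxylic acid | OC(=O)c1cc(Oc2cc(OCc3ccccc3)c(OCc3ccccc3)c(OCc3ccccc3)c2Oc2cc(OCc3ccccc3)c(OCc3ccccc3)c(OCc3ccccc3)c2)c2OC(c3ccccc3)(c3ccccc3)Oc2c1 | intermediate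
22 | 2,4-bis(benzyloxy)-6-[2,4,6-tris(benzyloxy)phenoxy]phenyl ester of acid 21 (depside ester) | O=C(Oc1c(Oc2c(OCc3ccccc3)cc(OCc3ccccc3)cc2OCc2ccccc2)cc(OCc2ccccc2)cc1OCc1ccccc1)c1cc(Oc2cc(OCc3ccccc3)c(OCc3ccccc3)c(OCc3ccccc3)c2Oc2cc(OCc3ccccc3)c(OCc3ccccc3)c(OCc3ccccc3)c2)c2OC(c3ccccc3)(c3ccccc3)Oc2c1 | intermediate
23 | 6-{2,4-bis(benzyloxy)-6-[2,4,6-tris(benzyloxy)phenoxy]phenoxy}-2,2-diphenyl-4-{3,4,5-tris(benzyloxy)-2-[3,4,5-tris(benzyloxy)phenoxy]phenoxy}-1,3-benzodioxole | C(c1ccccc1)Oc1cc(OCc2ccccc2)c(Oc2cc(OCc3ccccc3)cc(OCc3ccccc3)c2Oc2cc3OC(c4ccccc4)(c4ccccc4)Oc3c(Oc3cc(OCc4ccccc4)c(OCc4ccccc4)c(OCc4ccccc4)c3Oc3cc(OCc4ccccc4)c(OCc4ccccc4)c(OCc4ccccc4)c3)c2)c(OCc2ccccc2)c1 | intermediate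
24 | pseudopentafuhalol D | Oc1cc(O)c(Oc2cc(O)cc(O)c2Oc2cc(O)c(O)c(Oc3cc(O)c(O)c(O)c3Oc3cc(O)c(O)c(O)c3)c2)c(O)c1 | target

## Summary

**Total steps:** 17.

**Longest linear sequence:** 10 steps (11 → 12 → 13 → 17 → 18 → 19 → 20 → 21 → 22 → 23 → 24; steps 7, 8, 10–17).

**Three steps most likely to fail**

1. **Step 16 (proposed decarbonylative etherification).** Likely failure: slow C–O reductive elimination from Ni(II), or CO poisoning, giving proto-decarbonylated arene or recovered ester. Known-chemistry fallback: build ring C as an aryl bromide instead of a benzoate.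
   - Ketalise 5-bromopyrogallol 12 with Ph2CCl2 to 6-bromo-2,2-diphenyl-1,3-benzodioxol-4-ol.
   - O-arylate it by Chan–Lam coupling with 3,4,5-tris(benzyloxy)phenylboronic acid (from 13), which spares the ArBr.
   - Hydroxylate ring D by Vilsmeier/Dakin as in steps 11–12.
   - Attach ring E metal-free with [3,4,5-tris(benzyloxy)phenyl](2,4,6-trimethoxyphenyl)iodonium tosylate.
   - Join the resulting C–D–E aryl bromide to phenol 10 by classical Ullmann coupling (CuI/picolinic acid, K3PO4, DMSO) to reach the same 23.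

2. **Step 13 (Ullmann coupling of the di-ortho-substituted phenol 19 with aryl bromide 13).** Likely failure: low conversion or reductive debromination of 13. Fallback: metal-free O-arylation of 19 with the aryl(2,4,6-trimethoxyphenyl)iodonium salt derived from 13 (tBuOK, toluene, rt–60 °C); this ligand-coupling pathway at iodine(III) tolerates ortho-substituted phenols and transfers the less electron-rich aryl group.

3. **Step 5 (SNAr of hindered aryloxide 4 on fluoro-aldehyde 8).** Likely failure: sluggish substitution because the aldehyde is weakened as an activator by its ortho/para OBn groups, or oxidation of 4. Fallback: switch from SNAr to Cu-catalysed Ullmann coupling of 4 with 2-bromo-4,6-bis(benzyloxy)benzaldehyde (Vilsmeier product of 1-bromo-3,5-bis(benzyloxy)benzene), where the ortho-formyl group assists oxidative addition; then continue with step 6 unchanged.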